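**Retrosynthetic overview**

1. Target 25 ⇐ selective O8-angeloylation of diol 24 ⇐ OsO4 dihydroxylation of the C8=C9 alkene anti to the C7 angelate ⇐ oxazaborolidine (CBS) reduction of a cycloheptenone, which sets C7 under catalyst control.
2. Ring C (cycloheptane) is closed last, by a deoxygenative C5–C6 coupling between the cyclobutanone and the isopropyl ketone of a bicyclo[3.1.1]heptanone (proposed new step).
3. Rings A (six-membered) and B (cyclobutane) are formed together by an intramolecular vinylketene–alkene [2+2] cycloaddition of an acyclic C15 chain; the C1 silyloxy stereocenter on the tether fixes the alkene face.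
4. The C15 chain and its first stereocenter (C1) come from an organocatalytic asymmetric vinylogous Mukaiyama aldol of a senecioate-derived silyl dienolate with a keto-enal.
5. The keto-enal comes from (E)-4,4-dimethoxy-2-methylbut-2-enal and 3-methylbutan-2-one. Ring order: A+B, then C.

**Assumptions and naming**

- Tricyclic compounds are named on the longipinane skeleton with the target's numbering: C1 carbonyl carbon, C2=C3 (C3 bears a methyl, here called C12), C4 and C11 cyclobutane bridgeheads, C5 cyclobutane CH, C6 CMe2, C7–C9 oxygenated carbons, C10 quaternary C–Me. "3(12)-ene" means the exocyclic C3=CH2 isomer.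
- In step 4 the catalyst enantiomer that gives the (5S)-silyl ether is used. The (S)-catalyst is written; its antipode is taken if a Mosher check on desilylated 8 shows the opposite sense.
- The mixed anhydride 19 is made once in a single batch (step 10), kept as a filtered toluene solution under argon at −20 °C, and drawn on for both angeloylations (steps 11 and 15).
- The route is a proposal and has not been run; yields and selectivities are expectations from analogy.

**Route**

Step 1
Reactants: 1 (E)-4,4-dimethoxy-2-methylbut-2-enal; 2 3-methylbutan-2-one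
Product: 3 (4E,6E)-8,8-dimethoxy-2,6-dimethylocta-4,6-dien-3-one
Conditions: 2 (5 equiv), aq. NaOH (10 mol %), EtOH, 0 → 23 °C
Reagents that add atoms: none
Why: Claisen–Schmidt crossed aldol condensation: the enal has no α-hydrogen, only the methyl-side aldol of 2 can dehydrate, and the E-enone forms while the existing E-trisubstituted alkene is untouched.

Step 2
Reactants: 3 (4E,6E)-8,8-dimethoxy-2,6-dimethylocta-4,6-dien-3-one
Product: 5 (E)-3,7-dimethyl-6-oxooct-2-enal, via silyl enol ether 4 (not isolated)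
Conditions: Et3SiH, RhCl(PPh3)3 (1 mol %), PhMe, 50 °C; then 1 M HCl, THF, 0 °C
Reagents that add atoms: water, O
Why: Rhodium-catalysed 1,4-hydrosilylation of the enone (Ojima type) saturates only C8–C9, and the mild acid work-up hydrolyses the silyl enol ether and the acetal without E/Z isomerisation of the enal.

Step 3
Reactants: 6 methyl 3-methylbut-2-enoate
Product: 7 tert-butyl[(1-methoxy-3-methylbuta-1,3-dien-1-yl)oxy]dimethylsilane
Conditions: LiN(iPr)2, THF/DMPU, −78 °C; tBuMe2SiCl
Reagents that add atoms: tert-butyldimethylsilyl chloride, CC(C)(C)[Si](C)(C)Cl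
Why: γ-Deprotonation of the senecioate and O-silylation of the dienolate give the vinylogous silyl ketene acetal.

Step 4
Reactants: 5 (E)-3,7-dimethyl-6-oxooct-2-enal; 7 tert-butyl[(1-methoxy-3-methylbuta-1,3-dien-1-yl)oxy]dimethylsilane
Product: 8 methyl (2E,5S,6E)-5-[(tert-butyldimethylsilyl)oxy]-3,7,11-trimethyl-10-oxododeca-2,6-dienoate
Conditions: (S)-3,3′-bis[3,5-(CF3)2C6H3]-1,1′-binaphthyl-2,2′-disulfonimide (2 mol %), Et2O, −78 °C
Reagents that add atoms: none
Why: Catalytic asymmetric vinylogous Mukaiyama aldol under silylium counteranion-directed organocatalysis: the chiral disulfonimide anion shields one face of the silyl-activated aldehyde (the ketone is far less reactive), the dienolate attacks through its γ-carbon, and silyl transfer delivers the C1 (chain C5) stereocenter directly as its TBS ether.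

Step 5
Reactants: 8 methyl (2E,5S,6E)-5-[(tert-butyldimethylsilyl)oxy]-3,7,11-trimethyl-10-oxododeca-2,6-dienoate
Product: 9 potassium (2E,5S,6E)-5-[(tert-butyldimethylsilyl)oxy]-3,7,11-trimethyl-10-oxododeca-2,6-dienoate
Conditions: KOSiMe3, THF, 23 °C
Reagents that add atoms: potassium trimethylsilanolate, C[Si](C)(C)[O-].[K+]
Why: Anhydrous silanolate ester cleavage gives the carboxylate salt at room temperature, avoiding vinylogous elimination of the δ-silyloxy group and giving the salt needed for acid-free acid chloride formation.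

Step 6
Reactants: 9 potassium (2E,5S,6E)-5-[(tert-butyldimethylsilyl)oxy]-3,7,11-trimethyl-10-oxododeca-2,6-dienoate
Product: 12 (1R,2S,5R,7R)-2-[(tert-butyldimethylsilyl)oxy]-7-methyl-4-methylidene-7-(4-methyl-3-oxopentyl)bicyclo[3.1.1]heptan-6-one, via acid chloride 10 (not isolated), via vinylketene 11 (not isolated)
Conditions: (COCl)2, DMF (cat.), PhH, 0 → 23 °C; then slow addition to Et3N, PhMe, 110 °C (0.005 M)
Reagents that add atoms: none
Why: Intramolecular vinylketene–alkene [2+2] cycloaddition in the bridged (Snider) mode: the ketene carbonyl carbon bonds to the less substituted alkene carbon C11 and the ketene α-carbon to C10, the E-alkene places the C10 methyl over the three-carbon bridge, and the tether silyloxy group sits away from that methyl (allylic 1,3-strain), so one alkene face is attacked and C4, C10 and C11 are set.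

Step 7
Reactants: 12 (1R,2S,5R,7R)-2-[(tert-butyldimethylsilyl)oxy]-7-methyl-4-methylidene-7-(4-methyl-3-oxopentyl)bicyclo[3.1.1]heptan-6-one
Product: 15 (1S,4R,5S,10R,11R)-1-(tert-butyldimethylsilyloxy)longipin-3(12)-en-7-one, via trisylhydrazone 13 (not isolated), via tricyclic sulfonylhydrazide 14 (not isolated)
Conditions: 2,4,6-(iPr)3C6H2SO2NHNH2, 4 Å MS, CH2Cl2, 23 °C; then Me3SiOTf, iPr2NEt, −78 → 0 °C; then MeOH, 50 °C
Reagents that add atoms: none
Why: Proposed new method: a deoxygenative (traceless) intramolecular ketone–ketone coupling in which the strained, non-enolisable cyclobutanone alone condenses to sulfonylhydrazone 13, Me3SiOTf/iPr2NEt N-silylates it and turns the isopropyl ketone into its more substituted enol silane, this adds in a Mukaiyama–Mannich step to the activated C=N from the only face the tether can reach (C5–C6 bond and ring C, with attack through C8 leading only to a strained five-membered ring), and warming in MeOH expels sulfinic acid and N2 from the alkyl diazene so that the bridgehead C5 takes up hydrogen with forced retention; the closest known reaction types are the Myers reductive coupling of N-silyl sulfonylhydrazones with organolithiums, one-pot silyl triflate/amine enol silane formation–Mukaiyama additions, and Mannich additions of enol silanes to acylhydrazones.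

Step 8
Reactants: 15 (1S,4R,5S,10R,11R)-1-(tert-butyldimethylsilyloxy)longipin-3(12)-en-7-one
Product: 16 (1S,4R,5S,10R,11R)-1-(tert-butyldimethylsilyloxy)longipina-3(12),8-dien-7-one
Conditions: IBX, DMSO/PhF, 70 °C
Reagents that add atoms: none
Why: IBX dehydrogenation of a ketone to its enone (Nicolaou type) can only run toward C8–C9 because C6 is quaternary.

Step 9
Reactants: 16 (1S,4R,5S,10R,11R)-1-(tert-butyldimethylsilyloxy)longipina-3(12),8-dien-7-one
Product: 17 (1S,4R,5S,7R,10R,11R)-1-(tert-butyldimethylsilyloxy)longipina-3(12),8-dien-7-ol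
Conditions: (S)-Me-CBS (20 mol %), catecholborane, PhMe, −78 °C; then MeOH
Reagents that add atoms: none
Why: Corey–Bakshi–Shibata reduction sets C7 by catalyst control (quaternary C6 as the large group, vinyl C8 as the small one; the two ketone faces differ only remotely in this skeleton), and catecholborane reduces 1,2 without hydroborating the methylidene.

Step 10
Reactants: 18 angelic acid [(Z)-2-methylbut-2-enoic acid]
Product: 19 (Z)-2-methylbut-2-enoic 2,4,6-trichlorobenzoic anhydride
Conditions: 2,4,6-Cl3C6H2COCl (1.0 equiv), Et3N (1.05 equiv), PhMe, 0 → 23 °C; filtered from Et3NHCl under Ar, kept as a PhMe solution at −20 °C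
Reagents that add atoms: 2,4,6-trichlorobenzoyl chloride, O=C(Cl)c1c(Cl)cc(Cl)cc1Cl
Why: Mixed-anhydride formation (the activation half of the Yamaguchi esterification) by acylation of the triethylammonium angelate; no nucleophilic catalyst is present, so the Z geometry is kept, and one batch serves both angeloylations.

Step 11
Reactants: 17 (1S,4R,5S,7R,10R,11R)-1-(tert-butyldimethylsilyloxy)longipina-3(12),8-dien-7-ol; 19 (Z)-2-methylbut-2-enoic 2,4,6-trichlorobenzoic anhydride
Product: 20 (1S,4R,5S,7R,10R,11R)-1-(tert-butyldimethylsilyloxy)longipina-3(12),8-dien-7-yl (Z)-2-methylbut-2-enoate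
Conditions: 19 (3 equiv), Et3N (3 equiv), PhMe, 60 °C
Reagents that add atoms: none
Why: Yamaguchi esterification without a nucleophilic catalyst: the hindered allylic alcohol attacks the angeloyl carbonyl of the mixed anhydride (the trichlorobenzoyl carbonyl is blocked by its two ortho chlorines), with retention at C7 and with the Z (angelate) geometry kept.

Step 12
Reactants: 20 (1S,4R,5S,7R,10R,11R)-1-(tert-butyldimethylsilyloxy)longipina-3(12),8-dien-7-yl (Z)-2-methylbut-2-enoate
Product: 21 (1S,4R,5S,7R,10R,11R)-1-hydroxylongipina-3(12),8-dien-7-yl (Z)-2-methylbut-2-enoate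
Conditions: HF·pyridine, THF/pyridine, 0 → 23 °C
Reagents that add atoms: none
Why: Buffered fluoride desilylation frees the C1 alcohol and leaves the angelate and both alkenes intact.

Step 13
Reactants: 21 (1S,4R,5S,7R,10R,11R)-1-hydroxylongipina-3(12),8-dien-7-yl (Z)-2-methylbut-2-enoate
Product: 23 (4R,5S,7R,10R,11R)-1-oxolongipina-2,8-dien-7-yl (Z)-2-methylbut-2-enoate, via deconjugated enone 22 (not isolated)
Conditions: Dess–Martin periodinane, CH2Cl2, 0 → 23 °C; then DBU (5 mol %), CH2Cl2, 0 °C
Reagents that add atoms: none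
Why: Dess–Martin oxidation removes the control stereocenter at C1, and base-catalysed isomerisation moves the exocyclic alkene into conjugation to give the verbenone-type 3-methyl enone (any endocyclic alkene isomer carried from step 6 converges here).

Step 14
Reactants: 23 (4R,5S,7R,10R,11R)-1-oxolongipina-2,8-dien-7-yl (Z)-2-methylbut-2-enoate
Product: 24 (4R,5S,7S,8S,9S,10R,11R)-8,9-dihydroxy-1-oxolongipin-2-en-7-yl (Z)-2-methylbut-2-enoate
Conditions: OsO4 (3 mol %), NMO, acetone/H2O, 0 → 23 °C
Reagents that add atoms: N-methylmorpholine N-oxide, C[N+]1([O-])CCOCC1; water, O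
Why: Upjohn dihydroxylation takes the only non-conjugated alkene (C8=C9) in preference to the enone and angelate double bonds and adds anti to the allylic C7 ester (Kishi-type 1,2-induction) and anti to the C10 methyl, giving the C8/C9 cis-diol trans to the C7 oxygen.

Step 15
Reactants: 24 (4R,5S,7S,8S,9S,10R,11R)-8,9-dihydroxy-1-oxolongipin-2-en-7-yl (Z)-2-methylbut-2-enoate; 19 (Z)-2-methylbut-2-enoic 2,4,6-trichlorobenzoic anhydride
Product: 25 (4R,5S,7S,8S,9S,10R,11R)-9-hydroxy-1-oxolongipin-2-ene-7,8-diyl bis[(Z)-2-methylbut-2-enoate]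
Conditions: 19 (1.2 equiv), Et3N (1.5 equiv), PhMe, 40 °C
Reagents that add atoms: none
Why: Yamaguchi esterification with the preformed mixed anhydride is expected to take the C8 hydroxyl in preference to the C9 hydroxyl, which is shielded by the adjacent quaternary C10, and this completes the target.

**Compound list**

1 | (E)-4,4-dimethoxy-2-methylbut-2-enal | O=C/C(C)=C/C(OC)OC | starting material
2 | 3-methylbutan-2-one | CC(C)C(C)=O | starting material
3 | (4E,6E)-8,8-dimethoxy-2,6-dimethylocta-4,6-dien-3-one | CC(C)C(=O)/C=C/C(C)=C/C(OC)OC | intermediate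
4 | (6E)-8,8-dimethoxy-2,6-dimethyl-3-(triethylsilyloxy)octa-3,6-diene (enol ether geometry undefined) | CC(C)C(O[Si](CC)(CC)CC)=CC/C(C)=C/C(OC)OC | intermediate (not isolated)
5 | (E)-3,7-dimethyl-6-oxooct-2-enal | CC(C)C(=O)CC/C(C)=C/C=O | intermediate
6 | methyl 3-methylbut-2-enoate | COC(=O)C=C(C)C | starting material
7 | tert-butyl[(1-methoxy-3-methylbuta-1,3-dien-1-yl)oxy]dimethylsilane | COC(O[Si](C)(C)C(C)(C)C)=CC(C)=C | intermediate
8 | methyl (2E,5S,6E)-5-[(tert-butyldimethylsilyl)oxy]-3,7,11-trimethyl-10-oxododeca-2,6-dienoate | COC(=O)/C=C(\C)C[C@H](O[Si](C)(C)C(C)(C)C)/C=C(\C)CCC(=O)C(C)C | intermediate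
9 | potassium (2E,5S,6E)-5-[(tert-butyldimethylsilyl)oxy]-3,7,11-trimethyl-10-oxododeca-2,6-dienoate | [K+].[O-]C(=O)/C=C(\C)C[C@H](O[Si](C)(C)C(C)(C)C)/C=C(\C)CCC(=O)C(C)C | intermediate
10 | (2E,5S,6E)-5-[(tert-butyldimethylsilyl)oxy]-3,7,11-trimethyl-10-oxododeca-2,6-dienoyl chloride | ClC(=O)/C=C(\C)C[C@H](O[Si](C)(C)C(C)(C)C)/C=C(\C)CCC(=O)C(C)C | intermediate (not isolated)
11 | (5S,6E)-5-[(tert-butyldimethylsilyl)oxy]-7,11-dimethyl-3-methylidenedodeca-1,6-diene-1,10-dione (vinylketene) | O=C=CC(=C)C[C@H](O[Si](C)(C)C(C)(C)C)/C=C(\C)CCC(=O)C(C)C | intermediate (not isolated)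
12 | (1R,2S,5R,7R)-2-[(tert-butyldimethylsilyl)oxy]-7-methyl-4-methylidene-7-(4-methyl-3-oxopentyl)bicyclo[3.1.1]heptan-6-one | O=C1[C@H]2[C@@H](O[Si](C)(C)C(C)(C)C)CC(=C)[C@@H]1[C@@]2(C)CCC(=O)C(C)C | intermediate
13 | 2,4,6-triisopropylbenzenesulfonylhydrazone of 12 at the cyclobutanone carbonyl (C=N geometry undefined) | CC(C)c1cc(C(C)C)c(S(=O)(=O)NN=C2[C@H]3[C@@H](O[Si](C)(C)C(C)(C)C)CC(=C)[C@@H]2[C@@]3(C)CCC(=O)C(C)C)c(C(C)C)c1 | intermediate (not isolated)
14 | N′-[7-oxo-1-(tert-butyldimethylsilyloxy)longipin-3(12)-en-5-yl]-2,4,6-triisopropylbenzenesulfonohydrazide (15 with NH–NH–SO2Ar in place of H at C5) | C1CC(=O)C(C)(C)[C@]2(NNS(=O)(=O)c4c(C(C)C)cc(C(C)C)cc4C(C)C)[C@H]3[C@@H](O[Si](C)(C)C(C)(C)C)CC(=C)[C@@H]2[C@@]13C | intermediate (not isolated)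
15 | (1S,4R,5S,10R,11R)-1-(tert-butyldimethylsilyloxy)longipin-3(12)-en-7-one | C1CC(=O)C(C)(C)[C@@H]2[C@H]3[C@@H](O[Si](C)(C)C(C)(C)C)CC(=C)[C@@H]2[C@@]13C | intermediate
16 | (1S,4R,5S,10R,11R)-1-(tert-butyldimethylsilyloxy)longipina-3(12),8-dien-7-one | C1=CC(=O)C(C)(C)[C@@H]2[C@H]3[C@@H](O[Si](C)(C)C(C)(C)C)CC(=C)[C@@H]2[C@@]13C | intermediate
17 | (1S,4R,5S,7R,10R,11R)-1-(tert-butyldimethylsilyloxy)longipina-3(12),8-dien-7-ol | C1=C[C@@H](O)C(C)(C)[C@@H]2[C@H]3[C@@H](O[Si](C)(C)C(C)(C)C)CC(=C)[C@@H]2[C@@]13C | intermediate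
18 | angelic acid, (Z)-2-methylbut-2-enoic acid | C/C=C(/C)C(=O)O | starting material
19 | (Z)-2-methylbut-2-enoic 2,4,6-trichlorobenzoic anhydride | C/C=C(/C)C(=O)OC(=O)c1c(Cl)cc(Cl)cc1Cl | intermediate
20 | (1S,4R,5S,7R,10R,11R)-1-(tert-butyldimethylsilyloxy)longipina-3(12),8-dien-7-yl (Z)-2-methylbut-2-enoate | C1=C[C@@H](OC(=O)/C(C)=C\C)C(C)(C)[C@@H]2[C@H]3[C@@H](O[Si](C)(C)C(C)(C)C)CC(=C)[C@@H]2[C@@]13C | intermediate
21 | (1S,4R,5S,7R,10R,11R)-1-hydroxylongipina-3(12),8-dien-7-yl (Z)-2-methylbut-2-enoate | C1=C[C@@H](OC(=O)/C(C)=C\C)C(C)(C)[C@@H]2[C@H]3[C@@H](O)CC(=C)[C@@H]2[C@@]13C | intermediate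
22 | (4R,5S,7R,10R,11R)-1-oxolongipina-3(12),8-dien-7-yl (Z)-2-methylbut-2-enoate | C1=C[C@@H](OC(=O)/C(C)=C\C)C(C)(C)[C@@H]2[C@H]3C(=O)CC(=C)[C@@H]2[C@@]13C | intermediate (not isolated)
23 | (4R,5S,7R,10R,11R)-1-oxolongipina-2,8-dien-7-yl (Z)-2-methylbut-2-enoate | C1=C[C@@H](OC(=O)/C(C)=C\C)C(C)(C)[C@@H]2[C@H]3C(=O)C=C(C)[C@@H]2[C@@]13C | intermediate
24 | (4R,5S,7S,8S,9S,10R,11R)-8,9-dihydroxy-1-oxolongipin-2-en-7-yl (Z)-2-methylbut-2-enoate | O[C@@H]1[C@@H](OC(=O)/C(C)=C\C)C(C)(C)[C@@H]2[C@H]3C(=O)C=C(C)[C@@H]2[C@@]3(C)[C@@H]1O | intermediate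
25 | (4R,5S,7S,8S,9S,10R,11R)-9-hydroxy-1-oxolongipin-2-ene-7,8-diyl bis[(Z)-2-methylbut-2-enoate] (CNP0256888.1) | C/C=C(/C)C(=O)O[C@@H]1[C@@H](OC(=O)/C(C)=C\C)C(C)(C)[C@@H]2[C@H]3C(=O)C=C(C)[C@@H]2[C@@]3(C)[C@@H]1O | target

**Step count**

Total steps: 15. Longest linear sequence: 13 steps (1 → 25 through steps 1, 2, 4–9 and 11–15; steps 3 and 10 are one-step branches).

**Three steps most likely to fail, with fallbacks**

Step 7 (the proposed new ring closure). The addition of a fully substituted enol silane to a ketone-derived C=N is very congested, and the hydrazone may instead decompose by the Bamford–Stevens path. The fallback uses known chemistry, sets out from 12 and comes back at 15. Intramolecular aldol addition under equilibrating conditions (KOtBu, tBuOH/THF, 0 °C; only the more substituted enolate can close an unstrained ring onto the cyclobutanone) gives (1S,4R,5R,10R,11R)-5-hydroxy-1-(tert-butyldimethylsilyloxy)longipin-3(12)-en-7-one F1. Acylation of the tertiary alcohol with methyl chlorooxoacetate (DMAP, pyridine, CH2Cl2, 0 °C, no alkoxide so that retro-aldol is avoided) gives the methyl oxalate of F1, methyl 7-oxo-1-(tert-butyldimethylsilyloxy)longipin-3(12)-en-5-yl oxalate F2. Barton-type radical deoxygenation of the tertiary oxalate (Bu3SnH, AIBN, PhMe, 110 °C) gives 15; the bridgehead C5 radical can only take up hydrogen with retention.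

Step 6 (ketene cycloaddition). The alkene carries an allylic silyloxy group and the vinylketene may dimerise or give low facial selectivity. The fallback sets out from 9 and comes back at 12. Acid chloride 10 (made as in step 6) is quenched with pyrrolidine to give 1-[(2E,5S,6E)-5-(tert-butyldimethylsilyloxy)-3,7,11-trimethyl-10-oxododeca-2,6-dienoyl]pyrrolidine F3. Tf2O and 2,4,6-collidine in ClCH2CH2Cl (0 → 80 °C) convert the amide into the more electrophilic vinylketeniminium ion, whose intramolecular [2+2] cycloaddition (Ghosez-type keteniminium–alkene cycloaddition, same bridged regiochemistry and same tether control) gives the cyclobutaniminium triflate of 12, 1-[(1S,2S,5R,7R)-2-(tert-butyldimethylsilyloxy)-7-methyl-4-methylidene-7-(4-methyl-3-oxopentyl)bicyclo[3.1.1]heptan-6-ylidene]pyrrolidinium triflate F4. Hydrolysis with aqueous NaHCO3 returns 12.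

Step 4 (asymmetric vinylogous aldol). Silylium-type catalysis may give poor enantioselectivity with this aliphatic β,β-disubstituted enal. The fallback sets out from 5 and 7 and comes back at 8. A Lewis-base-catalysed vinylogous aldol addition (SiCl4, Denmark's chiral binaphthyldiamine-derived bisphosphoramide 2 mol %, iPr2NEt 10 mol %, CH2Cl2, −78 °C; aqueous KF/NaHCO3 work-up), a different activation mode with a broad record for conjugated aldehydes, gives the free alcohol methyl (2E,5S,6E)-5-hydroxy-3,7,11-trimethyl-10-oxododeca-2,6-dienoate F5. Silylation (tBuMe2SiOTf, 2,6-lutidine, CH2Cl2, −78 °C) then gives 8.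

**Further compounds**

F1 | step 7 | (1S,4R,5R,10R,11R)-5-hydroxy-1-(tert-butyldimethylsilyloxy)longipin-3(12)-en-7-one | C1CC(=O)C(C)(C)[C@]2(O)[C@H]3[C@@H](O[Si](C)(C)C(C)(C)C)CC(=C)[C@@H]2[C@@]13C
F2 | step 7 | methyl 7-oxo-1-(tert-butyldimethylsilyloxy)longipin-3(12)-en-5-yl oxalate | C1CC(=O)C(C)(C)[C@]2(OC(=O)C(=O)OC)[C@H]3[C@@H](O[Si](C)(C)C(C)(C)C)CC(=C)[C@@H]2[C@@]13C
F3 | step 6 | 1-[(2E,5S,6E)-5-(tert-butyldimethylsilyloxy)-3,7,11-trimethyl-10-oxododeca-2,6-dienoyl]pyrrolidine | O=C(/C=C(\C)C[C@H](O[Si](C)(C)C(C)(C)C)/C=C(\C)CCC(=O)C(C)C)N1CCCC1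
F4 | step 6 | 1-[(1S,2S,5R,7R)-2-(tert-butyldimethylsilyloxy)-7-methyl-4-methylidene-7-(4-methyl-3-oxopentyl)bicyclo[3.1.1]heptan-6-ylidene]pyrrolidinium trifluoromethanesulfonate | FC(F)(F)S(=O)(=O)[O-].C1CC[N+](C1)=C1[C@H]2[C@@H](O[Si](C)(C)C(C)(C)C)CC(=C)[C@@H]1[C@@]2(C)CCC(=O)C(C)C
F5 | step 4 | methyl (2E,5S,6E)-5-hydroxy-3,7,11-trimethyl-10-oxododeca-2,6-dienoate | COC(=O)/C=C(\C)C[C@H](O)/C=C(\C)CCC(=O)C(C)C
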